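If ligand and complex can go in by any route, we ask how many exchanges the ligand buys. We count turnovers E, the percent of one-exchanged complex plus twice that of two-exchanged complex. The south run ended at E 36.4% with 5.5% two-exchanged, the east run at 49.6% with 12.6%.

| flask | starting complex | incoming ligand | temperature | remark | time |
|---|---|---|---|---|---|
| south-east | 0.050 M | 0.045 M | 20 °C | run made earlier |  |
| west | 0.034 M | 0.045 M | 35 °C | run made earlier |  |
| south | 0.075 M | 0.045 M | 20 °C | run made earlier |  |
| east | 0.050 M | 0.068 M | 35 °C | run made earlier |  |
| Friday's | 0.050 M | 0.0450 M (fed, over 3.0 h) |  | the addition at 15 °C, then warmed to 35 °C; the feed brings no volume worth counting | 15 h |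
| Saturday's | 0.050 M | 0.0450 M (fed, over 3.0 h) | 35 °C | all else is in the flask from the start; the feed brings no volume worth counting | 15 h |
| Sunday's | 0.050 M (in portions, 4, over 3.0 h) | 0.0450 M | 35 °C | first portion at the start, last at 3.0 h | 15 h |
| Wednesday's | 0.050 M (fed, over 3.0 h) | 0.0450 M | 35 °C | all else is in the flask from the start; the feed brings no volume worth counting | 15 h |

- south-east (time / h: complex with two exchanged / %, complex with one exchanged / %, starting complex / %): 8.00: 6.2, 27.0, 28.2; 15.0: 8.0, 27.5, 20.9; 25.0: 9.3, 28.1, 17.6; 30.0: 7.6, 28.3, 17.4
- west (time / h: complex with two exchanged / %, complex with one exchanged / %, starting complex / %): 2.50: 7.7, 24.6, 32.2; 5.00: 9.6, 25.1, 23.2; 6.00: 9.7, 24.9, 21.8; 10.0: 10.7, 25.3, 17.6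
- south (time / h: complex with two exchanged / %, complex with one exchanged / %, starting complex / %): 2.00: 2.1, 20.3, 58.8; 6.00: 3.6, 24.8, 39.6; 12.0: 4.8, 25.4, 34.2; 20.0: 5.5, 25.4, 31.9
- east (time / h: complex with two exchanged / %, complex with one exchanged / %, starting complex / %): 1.00: 4.7, 23.2, 42.8; 3.00: 10.2, 25.5, 24.2; 6.00: 12.2, 24.5, 16.7; 10.0: 12.6, 24.4, 15.7

(scatter of a reading: 0.5 percentage points)

- the earlier runs were read with a standard deviation of 0.5 percentage points

- which flask leads in amount of complex with two exchanged, in percent of the starting complex charged ("all alike" within 1.5 percentage points) (Friday's / Saturday's / Sunday's / Wednesday's / all alike)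
- how much complex with two exchanged is there at the end, in percent of the starting complex charged: Friday's
- how much complex with two exchanged is there at the end, in percent of the starting complex charged: Saturday's
- how much complex with two exchanged is there at the end, in percent of the starting complex charged: Sunday's
- how much complex with two exchanged is there at the end, in percent of the starting complex charged: Wednesday's

The east run stops changing with 15.7% starting complex still there, so we reckon its 0.068 M of ligand as divided: 0.0248 M into exchanges, the rest into a loss no reading shows, or 1.74 lost per exchange. Two rates count, then: loss of ligand and exchange. We take their ratio ρ as σ times ligand over complex. Dividing by the charged ratio gives 1.28: this is σ, the ligand lost per exchange at equal ligand and complex, a selectivity factor, here a reading. At 20 °C, the south-east and south runs, charged at ratios 0.900 and 0.600, read 1.19 and 1.08, lower than σ.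

Charged at once, our amounts give ρ = 1.15 and E of 41.8%. Reckoned on the charges, feeding ligand into the full complex charge, as Friday's and Saturday's do, gives ρ = 0.288 with a quarter of the ligand in, lower than at once; Sunday's first portion, against the full ligand charge, gives 4.61, higher than at once, and Wednesday's feed gives the same with a quarter of the complex in. So we expect Saturday's and Friday's ahead, Sunday's and Wednesday's behind.

The forecast said all alike, with 8%, 8%, 8.1% and 8.3% for Friday's, Saturday's, Sunday's and Wednesday's, since “the addition history should largely be forgotten”. The flasks give 11.0%, 13.9%, 3.99% and 2.74%, so Saturday's leads.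

    complex with one exchanged + incoming ligand → leaving ligand + complex with two exchanged (k = 0.00410 L mol⁻¹ s⁻¹, Ea = 70.0 kJ mol⁻¹)
    starting complex + incoming ligand → leaving ligand + complex with one exchanged (k = 0.00430 L mol⁻¹ s⁻¹, Ea = 51.0 kJ mol⁻¹)
    2 incoming ligand → self-condensation product (k = 0.00640 L mol⁻¹ s⁻¹, Ea = 70.0 kJ mol⁻¹)
    leaving ligand + starting complex → side product (k = 0.0350 L mol⁻¹ s⁻¹, Ea = 57.0 kJ mol⁻¹)
    (constants at 35 °C)

In Wednesday's flask, self-condensation did half its turnover within 0.304 h, while complex was still being fed, and at 0.304 h it took ligand 17 times as fast as the first exchange. In Saturday's flask, ligand averaged 0.00954 M over the feed, less than the 0.0450 M charged. Ligand in self-condensation product per exchange ended at 0.747 in Saturday's and 3.34 in Wednesday's, or 2.90 times our at-once ρ.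

A neighbour of Wednesday's holds 0.18 M of ligand. Keeping that factor, σ gives ρ = 13.4 and E of 25.1%. The flask gives E of 26.1% and 4.50% two-exchanged complex.

(The earlier runs and the new flask come from a simulation for an exercise, noise included.)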